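The readings are simulated from invented constants.

How far does the larch run get in 32 min, and what power of [starting material] does the first rate follow?

| flask | starting material | time |
|---|---|---|
| birch | 0.0800 M |  |
| ash | 0.160 M |  |
| larch | 0.520 M | 32 min |

- birch run (time / min: [product] / M): 1.8: 0.0022; 5.5: 0.0039; 11: 0.0106; 17: 0.0211; 24: 0.0384; 32: 0.0554
- ash run (time / min: [product] / M): 1.8: 0.0036; 5.5: 0.0065; 11: 0.0266; 17: 0.0644; 24: 0.1149; 32: 0.1452

(each reading ± 0.001 M)

1. the power of [starting material] that the first rate follows, about the charge of the birch run; measure it at two percent of starting material made into product (one fixed amount of product, the same in the runs compared)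
2. product in the larch run at 32 min, as a share of the starting material charged

- Overall: starting material -> product.
- Constant volume, constant temperature.
- A reading of a species includes what of it is bound.
- An order is taken over about fifteen percent of the charge, up and down.

Two chemists agree on the early readings. At 5.5 min the ash run, with twice the charge of the birch run, holds 1.67 times its product, which gives an order near 0.737. That is a ratio at equal time, not at equal product, and it carries the scatter of the readings.

They part over the larch run. The second chemist takes the steepest ash stretch, 0.00721 M min⁻¹, as a ceiling, and over 32 min that makes 44.4% of the larch charge. The ceiling does describe the ash run from 11 min to 24 min, where the rate goes from 0.00630 M min⁻¹ to 0.00721 M min⁻¹. But the steepest birch stretch reads 0.00247 M min⁻¹, so from the birch run to the ash run the steepest stretch read off the readings rose by more than the charge did.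

The first chemist, whom I follow, sees autocatalysis and counts odds instead. From 17 min to 24 min the ash run gives 0.190 min⁻¹: this is the odds rate, the growth per minute of ln([product]/(charge − [product])). The birch run gives 0.135 min⁻¹. Even odds fall near 24.6 min in the birch run and 19.1 min in the ash run. Carrying that shortening on as a power of the charge puts them at 12.4 min in the larch run. I keep the ash odds rate, which leaves 3.73 units of ln odds by 32 min, so my share is 97.6%.

The forecast, which sees “clear autocatalysis”, gave order 0.7 and 93%, lower than my share.

The simulation gives order 0.80 and 97.2%.

    2 starting material ⇌ intermediate + starting material (6.900 M⁻¹ min⁻¹, 10.68 M⁻¹ min⁻¹)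
    intermediate → product (0.03264 min⁻¹)
    starting material + product → 2 product (2.472 M⁻¹ min⁻¹)
    2 starting material ⇌ idle substrate dimer, settled at all times (8.150 M⁻¹)

Where two percent of the starting material of the birch run have turned, the rate of product formation in the ash run is 0.0013 M min⁻¹ against 7.6 × 10⁻⁴ M min⁻¹ in the birch run. The larch share corresponds to an odds rate of 0.180 min⁻¹ after my even-odds time, lower than the ash 0.190 min⁻¹. In the birch run, the quarter and half times 16.7 min and 25.5 min give ln(3) over their gap, 0.125 min⁻¹, against 0.135 min⁻¹ from the readings.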